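**Retrosynthetic overview**
- Guajadial C ⇐ mild removal of two aryl Boc groups ⇐ key step: palladium-catalysed decarboxylative benzylation/allylic etherification that joins a semicyclic terpene diene (fragment 1) to a benzhydryl carbonate (fragment 2). It forms the CH2–CH(Ph) bond, the spiro C–O bond, the pyran ring and both new stereocentres.
- Fragment 1 ⇐ Wittig methylenation of a Δ1(8a)-octalone ⇐ α′-selenenylation, 1,4-reduction and selenoxide elimination of a cis-fused enone ⇐ Diels–Alder reaction of (S)-cryptone with a Danishefsky-type diene, then methylenation and hydrogenation to set the methyl centre.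
- Fragment 2 ⇐ PhLi addition, Boc migration and silylation on tri-Boc triformylphloroglucinol ⇐ Duff formylation ⇐ phloroglucinol made from resorcinol by iridium-catalysed C–H borylation and oxidation.
- Ring order: ring A (cryptone), ring B (Diels–Alder), pyran ring last (key step); the aromatic ring comes from resorcinol.

Phosphoramidite L1 (O,O′-1,1′-binaphthyl-2,2′-diyl N,N-bis(1-phenylethyl)phosphoramidite, the diastereomer with the axis unlike both carbon centres) is used as the antipode that gives the (R) benzylic centre in step 15; the first run shows the sense of induction.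

**Fragment 1 (diene 15)**

Step 1
Reactants: 1 3-methylbutanal; 2 but-3-en-2-one
Product: 4 (S)-4-isopropylcyclohex-2-en-1-one [(S)-cryptone], via (S)-2-isopropyl-5-oxohexanal 3 (not isolated)
Conditions: (S)-2-(methoxydiphenylmethyl)pyrrolidine (5 mol %), ethyl 3,4-dihydroxybenzoate (20 mol %), neat, 4 °C, 36 h; then LiOH (0.2 equiv), iPrOH/H2O, rt
Reagents that add atoms: none
Why: Enamine-catalysed Michael addition (the (S)-diarylprolinol ether shields one enamine face and sets the (S) centre) followed by intramolecular aldol condensation gives the known (S)-cryptone.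

Step 2
Reactants: 5 (E)-4-methoxybut-3-en-2-one
Product: 6 (E)-tert-butyl[(4-methoxybuta-1,3-dien-2-yl)oxy]dimethylsilane
Conditions: TBSOTf, Et3N, Et2O, 0 °C → rt
Reagents that add atoms: tert-butyldimethylsilyl trifluoromethanesulfonate, CC(C)(C)[Si](C)(C)OS(=O)(=O)C(F)(F)F
Why: Soft enolisation and O-silylation of the vinylogous ester give a Danishefsky-type diene whose TBS enol ether survives the next two steps.

Step 3
Reactants: 4 (S)-cryptone; 6 the silyloxy diene
Product: 7 (4S,4aS,8S,8aR)-6-[(tert-butyldimethylsilyl)oxy]-8-methoxy-4-isopropyl-3,4,4a,5,8,8a-hexahydronaphthalen-1(2H)-one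
Conditions: PhMe, BHT (cat.), 170 °C (sealed tube), 48 h
Reagents that add atoms: none
Why: Diels–Alder reaction in which the nucleophilic CH2 terminus of 6 bonds to the enone β-carbon, the diene adds suprafacially (cis ring fusion) to the face anti to the isopropyl group, and endo approach places OMe syn to the carbonyl carbon (that centre is lost later).

Step 4
Reactants: 7 the Diels–Alder adduct
Product: 8 tert-butyl{[5-methoxy-4-methylidene-1-isopropyl-1,2,3,4,4a,5,8,8a-octahydronaphthalen-7-yl]oxy}dimethylsilane (all four stereocentres as in 7)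
Conditions: Cp2TiMe2 (2.5 equiv), PhMe/THF, 70 °C, dark
Reagents that add atoms: dimethyltitanocene, C[Ti](C)(C1C=CC=C1)C1C=CC=C1
Why: Petasis methylenation through non-basic titanocene methylidene converts the hindered ketone to the exocyclic alkene without epimerising the adjacent cis ring-fusion centre or touching the silyl enol ether.

Step 5
Reactants: 8 the exocyclic alkene
Product: 10 (4aS,5R,8S,8aS)-5-methyl-8-isopropyl-4a,5,6,7,8,8a-hexahydronaphthalen-2(1H)-one, via hydrogenated silyl enol ether 9 (not isolated)
Conditions: H2 (1 atm), PtO2 (5 mol %), NaHCO3, EtOAc, rt; filter; then HCl (1 M), THF, 0 °C → rt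
Reagents that add atoms: none
Why: Heterogeneous hydrogenation delivers hydrogen to the exocyclic alkene from the convex α-face of the cis-fused bicycle (the β-face is covered by ring B and its OMe group), setting the methyl centre with methyl β, and the acid step hydrolyses the silyl enol ether with β-elimination of methanol to the enone.

Step 6
Reactants: 10 the cis-fused enone
Product: 11 1-(phenylselanyl) derivative of 10 (PhSe on C-1 on the face of H-8a)
Conditions: LiN(iPr)2 (1.1 equiv), THF, −78 °C; PhSeCl, −78 °C
Reagents that add atoms: benzeneselenenyl chloride, Cl[Se]c1ccccc1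
Why: Kinetic deprotonation of the enone can only occur at the α′ carbon (cross-conjugated enolate), and selenenylation from the convex face marks, cis to H-8a, the carbon that must become olefinic.

Step 7
Reactants: 11 the α′-selenide
Product: 14 (4aR,5R,8S)-5-methyl-8-isopropyl-4,4a,5,6,7,8-hexahydronaphthalen-2(3H)-one, via saturated selenide 12 (not isolated), via selenoxide 13 (not isolated)
Conditions: Li[HB(sBu)3] (1.1 equiv), THF, −78 °C; NH4Cl (aq); then H2O2 (30%), pyridine, CH2Cl2, 0 °C → rt
Reagents that add atoms: none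
Why: Conjugate hydride reduction removes the C3=C4 double bond, then selenide oxidation and syn selenoxide elimination, whose only β-hydrogen is H-8a, place the enone double bond at C1=C8a regiospecifically (a cross-conjugated dienone, which would aromatise, is never formed).

Step 8
Reactants: 14 the Δ1(8a)-enone
Product: 15 (4aR,5R,8S)-5-methyl-2-methylidene-8-isopropyl-2,3,4,4a,5,6,7,8-octahydronaphthalene (fragment 1)
Conditions: Ph3PCH3Br (1.5 equiv), KN(SiMe3)2 (1.4 equiv), THF, 0 °C; then 14, 0 °C → rt
Reagents that add atoms: methyltriphenylphosphonium bromide, C[P+](c1ccccc1)(c1ccccc1)c1ccccc1.[Br-]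
Why: Wittig methylenation of the enone carbonyl gives the semicyclic 1,3-diene, and with no excess base at 0 °C the γ-positions (C-4a, C-8) are not enolised.

**Fragment 2 (carbonate 26)**

Step 9
Reactants: 16 resorcinol
Product: 17 1,3-bis(methoxymethoxy)benzene
Conditions: MOMCl (2.4 equiv), iPr2NEt, CH2Cl2, 0 °C → rt
Reagents that add atoms: chloromethyl methyl ether, COCCl
Why: Williamson-type acetal protection masks both phenols and provides the steric bias for the next step.

Step 10
Reactants: 17 the bis-MOM ether
Product: 18 2-[3,5-bis(methoxymethoxy)phenyl]-4,4,5,5-tetramethyl-1,3,2-dioxaborolane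
Conditions: [Ir(OMe)(cod)]2 (1.5 mol %), 4,4′-di-tert-butyl-2,2′-bipyridine (3 mol %), B2pin2 (1.0 equiv), hexane, 80 °C
Reagents that add atoms: bis(pinacolato)diboron, CC1(C)OB(OC1(C)C)B1OC(C)(C)C(C)(C)O1
Why: Iridium-catalysed aromatic C–H borylation is sterically controlled and functionalises only the C–H that is meta to both substituents.

Step 11
Reactants: 18 the aryl boronate
Product: 20 benzene-1,3,5-triol (phloroglucinol), via 3,5-bis(methoxymethoxy)phenol 19 (not isolated)
Conditions: KHSO5 (as 2KHSO5·KHSO4·K2SO4), acetone/H2O, rt, 15 min; then HCl (3 M), MeOH, 50 °C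
Reagents that add atoms: potassium peroxymonosulfate, [K+].[O-]S(=O)(=O)OO
Why: ipso-Oxidation of the aryl boronate gives the phenol and acid-catalysed methanolysis of the MOM acetals then frees phloroglucinol.

Step 12
Reactants: 20 phloroglucinol
Product: 21 2,4,6-trihydroxybenzene-1,3,5-tricarbaldehyde
Conditions: hexamethylenetetramine (2.2 equiv), CF3CO2H, 100 °C, 2.5 h; then HCl (3 M), 100 °C, 1 h
Reagents that add atoms: hexamethylenetetramine, C1N2CN3CN1CN(C2)C3; water, O
Why: Duff formylation (aminomethylation, internal redox to the iminium, hydrolysis) occurs at all three equivalent positions of the very electron-rich ring; the yield is known to be low but the procedure is established.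

Step 13
Reactants: 21 the trialdehyde
Product: 22 2,4,6-tris[(tert-butoxycarbonyl)oxy]benzene-1,3,5-tricarbaldehyde
Conditions: Boc2O (3.6 equiv), iPr2NEt, DMAP (10 mol %), THF, 0 °C → rt
Reagents that add atoms: di-tert-butyl dicarbonate, CC(C)(C)OC(=O)OC(=O)OC(C)(C)C
Why: DMAP-catalysed O-acylation turns the three hydrogen-bonded phenols into aryl tert-butyl carbonates, the groups needed for the migration in step 14 and removable without acid at the end.

Step 14
Reactants: 22 the tri-Boc trialdehyde; 23 phenyllithium
Product: 26 rac-tert-butyl {[2,4-bis[(tert-butoxycarbonyl)oxy]-6-[(tert-butyldimethylsilyl)oxy]-3,5-diformylphenyl](phenyl)methyl} carbonate (fragment 2), via lithium alkoxide 24 (not isolated), via lithium phenoxide 25 (not isolated)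
Conditions: PhLi (1.0 equiv), THF, −78 °C, 20 min; TBSOTf (1.1 equiv), −78 → −40 °C; NaHCO3 (aq)
Reagents that add atoms: tert-butyldimethylsilyl trifluoromethanesulfonate, CC(C)(C)[Si](C)(C)OS(=O)(=O)C(F)(F)F
Why: 1,2-Addition of PhLi to one of three equivalent aldehydes (the anion formed deactivates the other two), O→O Boc migration from the neighbouring aryl carbonate to the alkoxide (the known entry to o-quinone-methide precursors) and O-silylation of the released phenoxide before it can eliminate; the new centre is racemic on purpose.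

**Coupling and end game**

Step 15
Reactants: 15 fragment 1; 26 fragment 2 (1.3 equiv)
Product: 27 5,7-bis-O-(tert-butoxycarbonyl)guajadial C
Conditions: Pd2(dba)3·CHCl3 (2.5 mol %), L1 (6 mol %; antipode chosen for the (R) benzylic centre), PhMe, 4 Å MS, 40 °C
Reagents that add atoms: none
Why: Proposed new method: zerovalent palladium ionises the benzhydrylic tert-butyl carbonate to an η3-benzyl complex, loss of CO2 gives tert-butoxide that desilylates the neighbouring aryl OTBS to form a C,O-palladacycle (a palladium-bound o-quinone methide), the exocyclic C=CH2 of 15 inserts into the Pd–benzyl bond with benzyl going to CH2, and the resulting η3-allyl palladium is closed by the phenoxide at its tertiary terminus (six-membered ring) with release of zerovalent palladium; the benzylic centre is set by the chiral phosphoramidite in the insertion step (the benzyl/quinone-methide complex epimerises quickly, so racemic 26 converges), and the spiro centre is argued to arise because palladium adds to the less hindered equatorial α-face of the methylene and the phenoxide attacks anti to palladium on the axial β-face; the closest known reactions are the Larock heteroannulation of 1,3-dienes with o-iodophenols, palladium-catalysed substitution of diarylmethyl carbonates through η3-benzyl complexes and decarboxylative zwitterion cycloadditions of vinyl benzoxazinanones, but a benzylic zwitterion adding to an unactivated 1,3-diene to give a spiro-chroman has not been shown.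

Step 16
Reactants: 27 the bis-Boc chroman
Product: 28 Guajadial C
Conditions: K2CO3 (0.2 equiv), MeOH/THF (1:1), 0 °C, 1 h; pH 6 phosphate buffer
Reagents that add atoms: none
Why: Base-catalysed methanolysis (transesterification) of the two aryl tert-butyl carbonates, activated by the ortho formyl groups, frees the phenols without acid, which the tertiary allylic aryl ether would not tolerate.

**Compound list**

1 | 3-methylbutanal (isovaleraldehyde) | CC(C)CC=O | starting material
2 | but-3-en-2-one (methyl vinyl ketone) | CC(=O)C=C | starting material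
3 | (S)-2-isopropyl-5-oxohexanal | CC(C)[C@H](CCC(C)=O)C=O | intermediate (not isolated)
4 | (S)-4-isopropylcyclohex-2-en-1-one, (S)-cryptone | CC(C)[C@@H]1CCC(=O)C=C1 | intermediate
5 | (E)-4-methoxybut-3-en-2-one | CO/C=C/C(C)=O | starting material
6 | (E)-tert-butyl[(4-methoxybuta-1,3-dien-2-yl)oxy]dimethylsilane | CO/C=C/C(=C)O[Si](C)(C)C(C)(C)C | intermediate
7 | (4S,4aS,8S,8aR)-6-[(tert-butyldimethylsilyl)oxy]-8-methoxy-4-isopropyl-3,4,4a,5,8,8a-hexahydronaphthalen-1(2H)-one; cis-fused, ring-fusion H atoms syn to iPr, OMe anti to H-8a | CC(C)[C@@H]1CCC(=O)[C@H]2[C@@H](OC)C=C(O[Si](C)(C)C(C)(C)C)C[C@@H]12 | intermediate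
8 | tert-butyl{[5-methoxy-4-methylidene-1-isopropyl-1,2,3,4,4a,5,8,8a-octahydronaphthalen-7-yl]oxy}dimethylsilane; stereocentres as in 7 | CC(C)[C@@H]1CCC(=C)[C@H]2[C@@H](OC)C=C(O[Si](C)(C)C(C)(C)C)C[C@@H]12 | intermediate
9 | tert-butyl{[5-methoxy-4-methyl-1-isopropyl-1,2,3,4,4a,5,8,8a-octahydronaphthalen-7-yl]oxy}dimethylsilane; methyl anti to H-4a, other centres as in 7 | CC(C)[C@@H]1CC[C@@H](C)[C@H]2[C@@H](OC)C=C(O[Si](C)(C)C(C)(C)C)C[C@@H]12 | intermediate (not isolated)
10 | (4aS,5R,8S,8aS)-5-methyl-8-isopropyl-4a,5,6,7,8,8a-hexahydronaphthalen-2(1H)-one; cis-fused | CC(C)[C@@H]1CC[C@@H](C)[C@H]2C=CC(=O)C[C@@H]12 | intermediate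
11 | 1-(phenylselanyl) derivative of 10; PhSe cis to H-8a | CC(C)[C@@H]1CC[C@@H](C)[C@H]2C=CC(=O)[C@H]([Se]c3ccccc3)[C@@H]12 | intermediate
12 | 3,4-dihydro derivative of 11 (saturated α-seleno ketone) | CC(C)[C@@H]1CC[C@@H](C)[C@H]2CCC(=O)[C@H]([Se]c3ccccc3)[C@@H]12 | intermediate (not isolated)
13 | Se-oxide of 12 | CC(C)[C@@H]1CC[C@@H](C)[C@H]2CCC(=O)[C@H]([Se](=O)c3ccccc3)[C@@H]12 | intermediate (not isolated)
14 | (4aR,5R,8S)-5-methyl-8-isopropyl-4,4a,5,6,7,8-hexahydronaphthalen-2(3H)-one | CC(C)[C@@H]1CC[C@@H](C)[C@H]2CCC(=O)C=C12 | intermediate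
15 | (4aR,5R,8S)-5-methyl-2-methylidene-8-isopropyl-2,3,4,4a,5,6,7,8-octahydronaphthalene (fragment 1) | CC(C)[C@@H]1CC[C@@H](C)[C@H]2CCC(=C)C=C12 | intermediate
16 | resorcinol | Oc1cccc(O)c1 | starting material
17 | 1,3-bis(methoxymethoxy)benzene | COCOc1cccc(OCOC)c1 | intermediate
18 | 2-[3,5-bis(methoxymethoxy)phenyl]-4,4,5,5-tetramethyl-1,3,2-dioxaborolane | COCOc1cc(OCOC)cc(c1)B1OC(C)(C)C(C)(C)O1 | intermediate
19 | 3,5-bis(methoxymethoxy)phenol | COCOc1cc(O)cc(OCOC)c1 | intermediate (not isolated)
20 | benzene-1,3,5-triol (phloroglucinol) | Oc1cc(O)cc(O)c1 | intermediate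
21 | 2,4,6-trihydroxybenzene-1,3,5-tricarbaldehyde | O=Cc1c(O)c(C=O)c(O)c(C=O)c1O | intermediate
22 | 2,4,6-tris[(tert-butoxycarbonyl)oxy]benzene-1,3,5-tricarbaldehyde | O=Cc1c(OC(=O)OC(C)(C)C)c(C=O)c(OC(=O)OC(C)(C)C)c(C=O)c1OC(=O)OC(C)(C)C | intermediate
23 | phenyllithium | [Li]c1ccccc1 | starting material
24 | lithium [2,4,6-tris[(tert-butoxycarbonyl)oxy]-3,5-diformylphenyl](phenyl)methanolate (racemic) | [Li]OC(c1ccccc1)c1c(OC(=O)OC(C)(C)C)c(C=O)c(OC(=O)OC(C)(C)C)c(C=O)c1OC(=O)OC(C)(C)C | intermediate (not isolated)
25 | lithium 3,5-bis[(tert-butoxycarbonyl)oxy]-2-{[(tert-butoxycarbonyl)oxy](phenyl)methyl}-4,6-diformylphenolate (racemic) | [Li]Oc1c(C=O)c(OC(=O)OC(C)(C)C)c(C=O)c(OC(=O)OC(C)(C)C)c1C(OC(=O)OC(C)(C)C)c1ccccc1 | intermediate (not isolated)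
26 | rac-tert-butyl {[2,4-bis[(tert-butoxycarbonyl)oxy]-6-[(tert-butyldimethylsilyl)oxy]-3,5-diformylphenyl](phenyl)methyl} carbonate (fragment 2) | CC(C)(C)[Si](C)(C)Oc1c(C=O)c(OC(=O)OC(C)(C)C)c(C=O)c(OC(=O)OC(C)(C)C)c1C(OC(=O)OC(C)(C)C)c1ccccc1 | intermediate
27 | 5,7-bis-O-(tert-butoxycarbonyl)guajadial C; spiro carbon S, benzylic carbon R, terpene centres as in 15 | CC(C)[C@@H]1CC[C@@H](C)[C@H]2CC[C@@]3(C=C12)C[C@H](c1ccccc1)c1c(OC(=O)OC(C)(C)C)c(C=O)c(OC(=O)OC(C)(C)C)c(C=O)c1O3 | intermediate
28 | Guajadial C; spiro carbon S, benzylic carbon R, ring-fusion CH R, methyl-bearing carbon R, isopropyl-bearing carbon S | CC(C)[C@@H]1CC[C@@H](C)[C@H]2CC[C@@]3(C=C12)C[C@H](c1ccccc1)c1c(O)c(C=O)c(O)c(C=O)c1O3 | target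

**Totals**

Total step count: 16. Longest linear sequence: 9 steps (steps 1, 3, 4, 5, 6, 7, 8, 15, 16); step 2 and steps 9–14 are side branches.

**Steps most likely to fail**

Step 15 (the proposed annulation; unproven, and the face selectivity at the spiro carbon rests on a conformational argument). Fallback with known chemistry, setting out from 22, 23 and 15 and returning at 27: 25 is generated as in step 14 but not silylated, then 15 and MgBr2·OEt2 are added at −78 °C and the mixture is warmed to 25 °C. Magnesium-assisted β-elimination of the benzylic tert-butyl carbonate gives 5-benzylidene-2,4-bis[(tert-butoxycarbonyl)oxy]-6-oxocyclohexa-1,3-diene-1,3-dicarbaldehyde F6. This o-quinone methide undergoes the thermal inverse-demand hetero-Diels–Alder reaction with the exocyclic methylene of 15, oxygen going to the disubstituted carbon; this is the cycloaddition used in biomimetic syntheses of this meroterpenoid family. Stereocontrol is then substrate-based only, and 27 is separated from its diastereomers by preparative HPLC.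

Step 3 (a γ-branched cyclohexenone is a sluggish dienophile and the diene may decompose at 170 °C). Fallback setting out from 2 and 4 and returning at 10: 2 is silylated (TBSOTf, Et3N) to tert-butyl(buta-1,3-dien-2-yloxy)dimethylsilane F1. F1 adds to 4 under the mixed Lewis acid AlBr3/AlMe3 (PhMe/CH2Cl2, −5 °C), a system made for hindered cyclohexenones, to give the cis-fused 6-[(tert-butyldimethylsilyl)oxy]-4-isopropyl-3,4,4a,5,8,8a-hexahydronaphthalen-1(2H)-one F2. Cp2TiMe2 converts F2 into the 1-methylidene compound F3, and hydrogenation over PtO2 gives the 1-methyl silyl enol ether F4. Pd(OAc)2 in MeCN (Saegusa–Ito dehydrosilylation by stoichiometric divalent palladium, whose β-hydride loss can only create the C3=C4 bond) then delivers 10.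

Step 14 (one-pot addition, migration and silylation on a tris-aldehyde; the aryl silyl ether may not survive isolation). Fallback setting out from 25 and returning at 27: the cold solution of 25 is capped with Boc2O instead of TBSOTf to give rac-tert-butyl {[2,4,6-tris[(tert-butoxycarbonyl)oxy]-3,5-diformylphenyl](phenyl)methyl} carbonate F5. F5 takes the place of 26 in step 15; the palladium-bound tert-butoxide released on ionisation then removes the adjacent aryl Boc group by acyl transfer instead of desilylation before the diene inserts.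

**Further compounds**

F1 | step 3 | tert-butyl(buta-1,3-dien-2-yloxy)dimethylsilane | C=CC(=C)O[Si](C)(C)C(C)(C)C
F2 | step 3 | cis-fused 6-[(tert-butyldimethylsilyl)oxy]-4-isopropyl-3,4,4a,5,8,8a-hexahydronaphthalen-1(2H)-one; ring-fusion H atoms syn to iPr | CC(C)[C@@H]1CCC(=O)[C@H]2CC=C(O[Si](C)(C)C(C)(C)C)C[C@@H]12
F3 | step 3 | 1-methylidene analogue of F2 | CC(C)[C@@H]1CCC(=C)[C@H]2CC=C(O[Si](C)(C)C(C)(C)C)C[C@@H]12
F4 | step 3 | 1-methyl analogue of F2; methyl anti to H-8a | CC(C)[C@@H]1CC[C@@H](C)[C@H]2CC=C(O[Si](C)(C)C(C)(C)C)C[C@@H]12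
F5 | step 14 | rac-tert-butyl {[2,4,6-tris[(tert-butoxycarbonyl)oxy]-3,5-diformylphenyl](phenyl)methyl} carbonate | CC(C)(C)OC(=O)Oc1c(C=O)c(OC(=O)OC(C)(C)C)c(C=O)c(OC(=O)OC(C)(C)C)c1C(OC(=O)OC(C)(C)C)c1ccccc1
F6 | step 15 | 5-benzylidene-2,4-bis[(tert-butoxycarbonyl)oxy]-6-oxocyclohexa-1,3-diene-1,3-dicarbaldehyde | O=C1C(C=O)=C(OC(=O)OC(C)(C)C)C(C=O)=C(OC(=O)OC(C)(C)C)C1=Cc1ccccc1
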